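**Plan**

- Retrosynthetic cuts: first the four O–CH2Ph bonds; then the second carbonyl of the dione and the CH2–aryl bond of the C8 side chain, back to a C8 acetyl group; then a sacrificial formyl group on C3 and the C3=C4 unsaturation; last O1–C2 and C3–C4 of the pyran ring.
- Enabling feature: the pyran ring (O1, C2, C3, C4 fused on the C4a–C8a edge of the phloroglucinol ring) holds the only stereocentre, C2, which is benzylic and bonded to O1. C4 sits on C4a ortho to O1, and C8, on the other side of O1, bears an acyl carbon. O1/C4a/C4 therefore map onto a salicylaldehyde that already carries the C8 acetyl group, and C2/C3 onto the β/α carbons of a cinnamaldehyde.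
- Forward: formylation and 4,6-dibenzylation of phloracetophenone give the salicylaldehyde, and a Wittig reaction gives the enal. The amine-catalysed annulation closes the pyran ring, the only ring made. Decarbonylation and hydrogenation give the 8-acetylflavan; α-arylation, oxidation and hydrogenolysis finish the aryl dione.
- Stereochemistry: C2 is set in the annulation by an (S)-diphenylprolinol silyl ether (face shielding of the iminium ion), and no later step touches it.

Key step: step 4

Assumption: the (S)-catalyst is taken to deliver the required arrangement at C2 by the usual shielding model for diarylprolinol silyl ethers; by the CIP rules this arrangement is 2R in the 3-formylchromenes 9 and F2 (C3 with its formyl group outranks the aryl group) and 2S in every other chromene and chroman of the route.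

**Route**

Step 1
Reactants: 1 2',4',6'-trihydroxyacetophenone (phloracetophenone)
Product: 3 3-acetyl-2,4,6-trihydroxybenzaldehyde, via aryl iminium chloride 2 (not isolated)
Conditions: POCl3 (1.1 equiv), DMF (1.5 equiv), EtOAc, 0 °C to rt; then H2O, 50 °C
Reagents that add atoms: N,N-dimethylformamide CN(C)C=O; water O
Why: Vilsmeier–Haack formylation of the very electron-rich acylphloroglucinol ring, whose two free positions are equivalent, should give one C-formyl product when about one equivalent of reagent is used cold, which holds back attack at the acetyl group (chromone formation) and a second formylation.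

Step 2
Reactants: 3 3-acetyl-2,4,6-trihydroxybenzaldehyde
Product: 4 3-acetyl-4,6-bis(benzyloxy)-2-hydroxybenzaldehyde
Conditions: BnBr (2.05 equiv), K2CO3 (2.2 equiv), DMF, 0 °C to rt
Reagents that add atoms: benzyl bromide BrCc1ccccc1
Why: Williamson etherification with two equivalents of benzyl bromide should alkylate the two outer hydroxyls, each para to one carbonyl and open on one side, and leave the hydroxyl wedged between formyl and acetyl, which is the most hindered and always has a carbonyl oxygen on either side to chelate it.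

Step 3
Reactants: 5 4-(benzyloxy)benzaldehyde
Product: 6 (E)-3-[4-(benzyloxy)phenyl]prop-2-enal
Conditions: Ph3P=CHCHO (1.05 equiv), PhMe, 80 °C
Reagents that add atoms: (triphenylphosphoranylidene)acetaldehyde O=CC=P(c1ccccc1)(c1ccccc1)c1ccccc1
Why: Wittig olefination with the stabilised formylmethylene ylide should give the E-enal, and the small excess of ylide is chosen to limit a second two-carbon homologation.

Step 4
Reactants: 4 3-acetyl-4,6-bis(benzyloxy)-2-hydroxybenzaldehyde; 6 (E)-3-[4-(benzyloxy)phenyl]prop-2-enal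
Product: 9 (2R)-8-acetyl-5,7-bis(benzyloxy)-2-[4-(benzyloxy)phenyl]-2H-chromene-3-carbaldehyde, via enamine oxa-Michael adduct 7 (not isolated), via aldol adduct 8 (not isolated)
Conditions: 6 (1.5 equiv), (S)-2-[diphenyl(trimethylsilyloxy)methyl]pyrrolidine (20 mol%), 2-nitrobenzoic acid (20 mol%), 4 Å MS, PhMe, 0 °C to rt
Reagents that add atoms: none
Why: The amine and enal 6 form an E-iminium ion; the phenol of 4, deprotonated by the carboxylate, adds to its β-carbon (oxa-Michael, O1–C2) to give enamine 7, whose α-carbon attacks the adjacent formyl group (C3–C4) to give aldol 8, and loss of water then delivers 9 and returns the catalyst. The closest known reaction is the diarylprolinol silyl ether catalysed domino oxa-Michael/aldol condensation of salicylaldehydes with cinnamaldehydes to 2-aryl-2H-chromene-3-carbaldehydes. The pyran ring closes in the aldol step by a 6-(enolexo)-exo-trig addition, and E1cB dehydration then places the C3=C4 double bond. C2 is set in the oxa-Michael step by the catalyst: the diphenyl(silyloxy)methyl group on the (S)-pyrrolidine carbon covers one face of the s-trans E-iminium ion, so oxygen adds to the other face, which corresponds to 2R in 9. The enamine must choose the formyl group over the acetyl group, which is secured because the acetyl carbonyl is a hindered, di-ortho-substituted ketone of much lower electrophilicity and only the aldehyde adduct can dehydrate irreversibly to a conjugated enal; the acyl carbon ends on C8 because the only free phenol of 4 lies between formyl and acetyl. Enantiopurity is guarded against the reversible oxa-Michael step by the acid co-catalyst, the sieves and the low temperature, which favour the irreversible aldol condensation over ring opening.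

Step 5
Reactants: 9 (2R)-8-acetyl-5,7-bis(benzyloxy)-2-[4-(benzyloxy)phenyl]-2H-chromene-3-carbaldehyde
Product: 10 1-{(2S)-5,7-bis(benzyloxy)-2-[4-(benzyloxy)phenyl]-2H-chromen-8-yl}ethan-1-one
Conditions: RhCl(PPh3)3 (1.1 equiv), degassed PhMe, 90–100 °C
Reagents that add atoms: none
Why: Tsuji–Wilkinson decarbonylation (oxidative addition of the formyl C–H bond to Rh(I), CO de-insertion, C–H reductive elimination) should replace the formyl group by hydrogen with the C3=C4 bond in place, under neutral conditions that offer no base or amine to open the pyran ring and leave the aryl ketone and benzyl ethers alone.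

Step 6
Reactants: 10 1-{(2S)-5,7-bis(benzyloxy)-2-[4-(benzyloxy)phenyl]-2H-chromen-8-yl}ethan-1-one
Product: 11 1-{(2S)-5,7-bis(benzyloxy)-2-[4-(benzyloxy)phenyl]-3,4-dihydro-2H-chromen-8-yl}ethan-1-one
Conditions: H2 (1 atm), RhCl(PPh3)3 (5 mol%), PhH–EtOH (1:1), rt
Reagents that add atoms: none
Why: Homogeneous hydrogenation with the chlororhodium tris(phosphine) catalyst should saturate the cis-disubstituted, styrene-type C3=C4 bond without hydrogenolysis of the benzyl ethers or of the benzylic C2–O1 bond and without reducing the ketone, so C2 stays as set.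

Step 7
Reactants: 11 1-{(2S)-5,7-bis(benzyloxy)-2-[4-(benzyloxy)phenyl]-3,4-dihydro-2H-chromen-8-yl}ethan-1-one; 12 1-(benzyloxy)-4-bromobenzene
Product: 13 1-{(2S)-5,7-bis(benzyloxy)-2-[4-(benzyloxy)phenyl]-3,4-dihydro-2H-chromen-8-yl}-2-[4-(benzyloxy)phenyl]ethan-1-one
Conditions: Pd2(dba)3 (2.5 mol%), Xantphos (6 mol%), NaOtBu (2.2 equiv), THF, 70 °C
Reagents that add atoms: none
Why: Palladium-catalysed α-arylation of a ketone enolate (Buchwald–Hartwig type) should arylate the methyl group, the only enolisable position, once, because the more acidic deoxybenzoin product rests as its enolate; the flavan has no base-sensitive site while the 4'-phenol is benzylated.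

Step 8
Reactants: 13 1-{(2S)-5,7-bis(benzyloxy)-2-[4-(benzyloxy)phenyl]-3,4-dihydro-2H-chromen-8-yl}-2-[4-(benzyloxy)phenyl]ethan-1-one
Product: 14 1-{(2S)-5,7-bis(benzyloxy)-2-[4-(benzyloxy)phenyl]-3,4-dihydro-2H-chromen-8-yl}-2-[4-(benzyloxy)phenyl]ethane-1,2-dione
Conditions: SeO2 (1.5 equiv), 1,4-dioxane–H2O (30:1), 90 °C
Reagents that add atoms: selenium dioxide O=[Se]=O
Why: Riley oxidation should convert the deoxybenzoin methylene, activated by both the ketone and the electron-rich aryl ring, into the second carbonyl, while the other benzylic positions (C2, C4, OCH2Ph) have no carbonyl activation and should remain.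

Step 9
Reactants: 14 1-{(2S)-5,7-bis(benzyloxy)-2-[4-(benzyloxy)phenyl]-3,4-dihydro-2H-chromen-8-yl}-2-[4-(benzyloxy)phenyl]ethane-1,2-dione
Product: 15 1-[(2S)-5,7-dihydroxy-2-(4-hydroxyphenyl)-3,4-dihydro-2H-chromen-8-yl]-2-(4-hydroxyphenyl)ethane-1,2-dione
Conditions: H2 (1 atm), 10% Pd/C, EtOAc–THF (1:1), rt, stopped when the benzyl ethers are consumed
Reagents that add atoms: none
Why: Catalytic hydrogenolysis should cleave the four aryl benzyl ethers faster than the hindered, electron-rich diaryl dione is reduced in an aprotic solvent, and its neutrality avoids the acid- or base-induced opening of the C2–O1 bond that a free 4'-phenol invites.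

**Compound list**

1 | 2',4',6'-trihydroxyacetophenone (phloracetophenone) | CC(=O)c1c(O)cc(O)cc1O | starting material
2 | [(3-acetyl-2,4,6-trihydroxyphenyl)methylidene]dimethylammonium chloride | CC(=O)c1c(O)cc(O)c(C=[N+](C)C)c1O.[Cl-] | intermediate
3 | 3-acetyl-2,4,6-trihydroxybenzaldehyde | CC(=O)c1c(O)cc(O)c(C=O)c1O | intermediate
4 | 3-acetyl-4,6-bis(benzyloxy)-2-hydroxybenzaldehyde | CC(=O)c1c(O)c(C=O)c(OCc2ccccc2)cc1OCc1ccccc1 | intermediate
5 | 4-(benzyloxy)benzaldehyde | O=Cc1ccc(OCc2ccccc2)cc1 | starting material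
6 | (E)-3-[4-(benzyloxy)phenyl]prop-2-enal | O=C/C=C/c1ccc(OCc2ccccc2)cc1 | intermediate
7 | 3-acetyl-4,6-bis(benzyloxy)-2-({(1S,2E)-1-[4-(benzyloxy)phenyl]-3-[(2S)-2-[diphenyl(trimethylsilyloxy)methyl]pyrrolidin-1-yl]prop-2-en-1-yl}oxy)benzaldehyde (oxa-Michael adduct held as its enamine with the catalyst) | CC(=O)c1c(O[C@H](c2ccc(OCc3ccccc3)cc2)/C=C/N2CCC[C@H]2C(c2ccccc2)(c2ccccc2)O[Si](C)(C)C)c(C=O)c(OCc2ccccc2)cc1OCc1ccccc1 | intermediate
8 | (2S)-8-acetyl-5,7-bis(benzyloxy)-2-[4-(benzyloxy)phenyl]-4-hydroxychromane-3-carbaldehyde (aldol adduct, drawn free of the catalyst; C3 and C4 not assigned, both are lost on dehydration) | CC(=O)c1c(OCc2ccccc2)cc(OCc2ccccc2)c2c1O[C@H](c1ccc(OCc3ccccc3)cc1)C(C=O)C2O | intermediate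
9 | (2R)-8-acetyl-5,7-bis(benzyloxy)-2-[4-(benzyloxy)phenyl]-2H-chromene-3-carbaldehyde | CC(=O)c1c(OCc2ccccc2)cc(OCc2ccccc2)c2c1O[C@H](c1ccc(OCc3ccccc3)cc1)C(C=O)=C2 | intermediate
10 | 1-{(2S)-5,7-bis(benzyloxy)-2-[4-(benzyloxy)phenyl]-2H-chromen-8-yl}ethan-1-one | CC(=O)c1c(OCc2ccccc2)cc(OCc2ccccc2)c2c1O[C@H](c1ccc(OCc3ccccc3)cc1)C=C2 | intermediate
11 | 1-{(2S)-5,7-bis(benzyloxy)-2-[4-(benzyloxy)phenyl]-3,4-dihydro-2H-chromen-8-yl}ethan-1-one | CC(=O)c1c(OCc2ccccc2)cc(OCc2ccccc2)c2c1O[C@H](c1ccc(OCc3ccccc3)cc1)CC2 | intermediate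
12 | 1-(benzyloxy)-4-bromobenzene | Brc1ccc(OCc2ccccc2)cc1 | starting material
13 | 1-{(2S)-5,7-bis(benzyloxy)-2-[4-(benzyloxy)phenyl]-3,4-dihydro-2H-chromen-8-yl}-2-[4-(benzyloxy)phenyl]ethan-1-one | O=C(Cc1ccc(OCc2ccccc2)cc1)c1c(OCc2ccccc2)cc(OCc2ccccc2)c2c1O[C@H](c1ccc(OCc3ccccc3)cc1)CC2 | intermediate
14 | 1-{(2S)-5,7-bis(benzyloxy)-2-[4-(benzyloxy)phenyl]-3,4-dihydro-2H-chromen-8-yl}-2-[4-(benzyloxy)phenyl]ethane-1,2-dione | O=C(C(=O)c1c(OCc2ccccc2)cc(OCc2ccccc2)c2c1O[C@H](c1ccc(OCc3ccccc3)cc1)CC2)c1ccc(OCc2ccccc2)cc1 | intermediate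
15 | 1-[(2S)-5,7-dihydroxy-2-(4-hydroxyphenyl)-3,4-dihydro-2H-chromen-8-yl]-2-(4-hydroxyphenyl)ethane-1,2-dione | O=C(C(=O)c1c(O)cc(O)c2c1O[C@H](c1ccc(O)cc1)CC2)c1ccc(O)cc1 | target

**Step count and risks**

Total steps: 9. Longest linear sequence: 8 (steps 1, 2, 4, 5, 6, 7, 8, 9); step 3 is a one-step branch.

Steps most likely to fail:

1. Step 4. The phenol sits between two carbonyl groups and is tied up in hydrogen bonds, so the oxa-Michael addition may be slow; self-condensation of the enal and loss of enantiopurity through the reversible addition could then take over. The fallback sets out from enal 6 and keeps the same annulation, but with a salicylaldehyde that lacks the acetyl group; the acyl carbon is put on C8 afterwards.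
   - Commercial 2,4,6-trihydroxybenzaldehyde is dibenzylated under the conditions of step 2. By symmetry only one hydroxyl, chelated to the formyl group, stays free, giving 2,4-bis(benzyloxy)-6-hydroxybenzaldehyde F1.
   - Annulation of this compound with 6 under the conditions of step 4 should give (2R)-5,7-bis(benzyloxy)-2-[4-(benzyloxy)phenyl]-2H-chromene-3-carbaldehyde F2.
   - Decarbonylation as in step 5 leads to (2S)-5,7-bis(benzyloxy)-2-[4-(benzyloxy)phenyl]-2H-chromene F3, and hydrogenation as in step 6 to (2S)-5,7-bis(benzyloxy)-2-[4-(benzyloxy)phenyl]chromane F4.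
   - NBS (1.0 equiv, CH2Cl2, −78 °C) should brominate the phloroglucinol ring at C8, the position flanked by the tied-back ring oxygen and therefore less hindered than C6, to give (2S)-5,7-bis(benzyloxy)-2-[4-(benzyloxy)phenyl]-8-bromochromane F5.
   - Bromine–lithium exchange (n-BuLi, THF, −78 °C) and acylation with N-methoxy-N-methylacetamide then return to the route at 11.

2. Step 5. The vinylic aldehyde needs heat to extrude CO, and at that temperature the 2H-chromene may open reversibly to an o-quinone methide by electrocyclic ring opening, which would erode the configuration at C2; CO extrusion from the hindered acyl–rhodium species may also stall. The fallback sets out from 9 and avoids the 2H-chromene 10 altogether.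
   - The C3=C4 bond is hydrogenated first (H2, 1 atm, Pd/C poisoned with pyridine so that the aryl benzyl ethers and the ketone are spared, EtOAc, rt) to (2S)-8-acetyl-5,7-bis(benzyloxy)-2-[4-(benzyloxy)phenyl]chromane-3-carbaldehyde F6, a mixture at C3.
   - This saturated aldehyde should lose CO with RhCl(PPh3)3 (1.1 equiv, PhMe, 80 °C) at a lower temperature than the enal, which rejoins the route at 11.

3. Step 9. Reduction of the 1,2-dione to an α-hydroxy ketone may compete with cleavage of the last benzyl ethers. The fallback sets out from 13 and moves the hydrogenolysis ahead of the oxidation.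
   - Hydrogenolysis (H2, Pd/C, EtOAc–MeOH), with only a hindered, chelated ketone present, should give 1-[(2S)-5,7-dihydroxy-2-(4-hydroxyphenyl)chroman-8-yl]-2-(4-hydroxyphenyl)ethan-1-one F7.
   - Acetylation (Ac2O, pyridine, DMAP, 0 °C to rt) gives the tetraacetate (2S)-2-(4-acetoxyphenyl)-8-[(4-acetoxyphenyl)acetyl]chromane-5,7-diyl diacetate F8.
   - Oxidation with SeO2 as in step 8 gives the dione tetraacetate (2S)-2-(4-acetoxyphenyl)-8-[(4-acetoxyphenyl)(oxo)acetyl]chromane-5,7-diyl diacetate F9.
   - Neutral deacetylation (NH4OAc, MeOH–H2O, rt) reaches the target 15.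

**Further compounds**

F1 | step 4 | 2,4-bis(benzyloxy)-6-hydroxybenzaldehyde | O=Cc1c(O)cc(OCc2ccccc2)cc1OCc1ccccc1
F2 | step 4 | (2R)-5,7-bis(benzyloxy)-2-[4-(benzyloxy)phenyl]-2H-chromene-3-carbaldehyde | c1c(OCc2ccccc2)cc(OCc2ccccc2)c2c1O[C@H](c1ccc(OCc3ccccc3)cc1)C(C=O)=C2
F3 | step 4 | (2S)-5,7-bis(benzyloxy)-2-[4-(benzyloxy)phenyl]-2H-chromene | c1c(OCc2ccccc2)cc(OCc2ccccc2)c2c1O[C@H](c1ccc(OCc3ccccc3)cc1)C=C2
F4 | step 4 | (2S)-5,7-bis(benzyloxy)-2-[4-(benzyloxy)phenyl]chromane | c1c(OCc2ccccc2)cc(OCc2ccccc2)c2c1O[C@H](c1ccc(OCc3ccccc3)cc1)CC2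
F5 | step 4 | (2S)-5,7-bis(benzyloxy)-2-[4-(benzyloxy)phenyl]-8-bromochromane | Brc1c(OCc2ccccc2)cc(OCc2ccccc2)c2c1O[C@H](c1ccc(OCc3ccccc3)cc1)CC2
F6 | step 5 | (2S)-8-acetyl-5,7-bis(benzyloxy)-2-[4-(benzyloxy)phenyl]chromane-3-carbaldehyde (C3 not assigned) | CC(=O)c1c(OCc2ccccc2)cc(OCc2ccccc2)c2c1O[C@H](c1ccc(OCc3ccccc3)cc1)C(C=O)C2
F7 | step 9 | 1-[(2S)-5,7-dihydroxy-2-(4-hydroxyphenyl)chroman-8-yl]-2-(4-hydroxyphenyl)ethan-1-one | O=C(Cc1ccc(O)cc1)c1c(O)cc(O)c2c1O[C@H](c1ccc(O)cc1)CC2
F8 | step 9 | (2S)-2-(4-acetoxyphenyl)-8-[(4-acetoxyphenyl)acetyl]chromane-5,7-diyl diacetate | CC(=O)Oc1ccc(CC(=O)c2c(OC(C)=O)cc(OC(C)=O)c3c2O[C@H](c2ccc(OC(C)=O)cc2)CC3)cc1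
F9 | step 9 | (2S)-2-(4-acetoxyphenyl)-8-[(4-acetoxyphenyl)(oxo)acetyl]chromane-5,7-diyl diacetate | CC(=O)Oc1ccc(C(=O)C(=O)c2c(OC(C)=O)cc(OC(C)=O)c3c2O[C@H](c2ccc(OC(C)=O)cc2)CC3)cc1
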